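**Strategy.** The cyclopentane (C1 quaternary C–OAc, C2 CH bearing the enal arm, C3 CH–OBz, C4 CH–CH3, C5 CH2) is cut at C4–C5 and C2–C3. C5–C1–C2 is read as the C4–C3–C2 unit of acetoacetate, with C1 a masked ketone and the ester on C2 the future enal arm; C3–C4 is an (E)-propenyl ether. A chiral dirhodium carboxylate turns the enoldiazoacetate into an enolcarbene that adds the enol ether across its vinylogous and carbenoid carbons, closing the ring and setting C3 and C4 in one operation. The C1 ketone later receives the side chain by vinyl addition, ozonolysis, crotylboration and cross-metathesis.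

Key step: step 5

Assumption: the facial sense of the (−)-α-pinene-derived crotylborane in step 10 is taken as drawn; the antipodal reagent would be used otherwise.

Remark: locants in the Why lines are the target ring locants defined above; compound names carry their own locants.

Step 1
Reactants: 1 methyl acetoacetate
Product: 2 methyl 2-diazo-3-oxobutanoate
Conditions: p-ABSA, Et3N, MeCN, 0 °C → rt
Reagents that add atoms: 4-acetamidobenzenesulfonyl azide (p-ABSA), CC(=O)Nc1ccc(cc1)S(=O)(=O)N=[N+]=[N-]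
Why: Regitz diazo transfer from the sulfonyl azide to the doubly activated methylene of the β-keto ester.

Step 2
Reactants: 2 methyl 2-diazo-3-oxobutanoate
Product: 3 methyl 3-[(tert-butyldimethylsilyl)oxy]-2-diazobut-3-enoate
Conditions: TBSOTf, Et3N, CH2Cl2, 0 °C
Reagents that add atoms: tert-butyldimethylsilyl triflate, CC(C)(C)[Si](C)(C)OS(=O)(=O)C(F)(F)F
Why: Soft enolisation and O-silylation of the acetyl group of the diazoacetoacetate should give the enoldiazoacetate.

Step 3
Reactants: 4 4-methoxybenzyl alcohol; 5 allyl bromide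
Product: 6 allyl 4-methoxybenzyl ether
Conditions: NaH, Bu4NI (cat.), THF/DMF, 0 °C → rt
Reagents that add atoms: none
Why: Williamson ether synthesis (SN2 of the sodium alkoxide on the allylic bromide).

Step 4
Reactants: 6 allyl 4-methoxybenzyl ether
Product: 7 (E)-1-methoxy-4-[(prop-1-en-1-yloxy)methyl]benzene, the (E)-propenyl PMB ether
Conditions: [Ir(cod)(PMePh2)2]PF6 (1 mol %, pre-activated with H2), THF, rt
Reagents that add atoms: none
Why: Iridium-hydride-catalysed allyl ether to enol ether isomerisation (1,3-hydrogen shift) is expected to give the E-propenyl ether under kinetic control.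

Step 5
Reactants: 3 methyl 3-[(tert-butyldimethylsilyl)oxy]-2-diazobut-3-enoate; 7 (E)-propenyl PMB ether
Product: 8 methyl (4R,5S)-2-[(tert-butyldimethylsilyl)oxy]-5-[(4-methoxybenzyl)oxy]-4-methylcyclopent-1-ene-1-carboxylate (methyl and PMB-oxy trans)
Conditions: Rh2(PTTL)4 (1 mol %, whichever enantiomer gives the (4R,5S) product), 7 (3 equiv), 4 Å MS, CH2Cl2, 0 °C, slow addition of 3
Reagents that add atoms: none
Why: Loss of N2 from 3 gives a rhodium enolcarbene whose unsubstituted vinylogous terminus (future C5) is attacked by the nucleophilic β-carbon of enol ether 7 (future C4), giving a vinylrhodium/oxocarbenium zwitterion. The C2–Rh σ-bond then closes onto the oxocarbenium carbon (C3) in a 5-exo-trig mode, forming C2–C3, releasing the catalyst and leaving C1=C2 as the silyl enol ether of a β-keto ester. The closest known reaction type is the dirhodium-catalysed formal [3+2] cycloaddition of vinyl- and enoldiazoacetates with vinyl ethers and enecarbamates. C4 is set in the first C–C bond formation, where the chiral carboxylate pocket selects the enol ether face (absolute control), and C3 in the ring closure, where the PMB-oxy group takes the position trans to the C4 methyl, which is also what the E-geometry of 7 delivers if the two bonds form in an asynchronous concerted way. The step needs vinylogous rather than carbenoid-carbon reactivity (no cyclopropanation) and the C4–C5/C2–C3 regiochemistry; the bare CH2 terminus, the bulky carboxylate ligands, the polar solvent and the trans-disubstituted enol ether (a poor cyclopropanation partner) favour the former, and the polarity of the enol ether (nucleophilic carbon, oxygen-stabilised cation) fixes the latter.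

Step 6
Reactants: 8 cyclopentene ester
Product: 9 [(4R,5S)-2-[(tert-butyldimethylsilyl)oxy]-5-[(4-methoxybenzyl)oxy]-4-methylcyclopent-1-en-1-yl]methanol
Conditions: i-Bu2AlH (2.5 equiv), CH2Cl2, −78 → −20 °C; Rochelle salt work-up
Reagents that add atoms: none
Why: Hydride reduction of the vinylogous-carbonate-type ester to the primary allylic alcohol should leave the silyl enol ether and both stereocentres untouched under a neutral work-up.

Step 7
Reactants: 9 allylic alcohol
Product: 12 (2S,3S,4R)-2-{[(tert-butyldimethylsilyl)oxy]methyl}-3-[(4-methoxybenzyl)oxy]-4-methylcyclopentan-1-one (2,3-cis, 3,4-trans), via lithium alkoxide 10 (not isolated), via lithium enolate 11 (not isolated)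
Conditions: n-BuLi (1.0 equiv), THF, −78 → −40 °C; 2,6-di-tert-butylphenol, −78 °C; aq. NH4Cl; used at once
Reagents that add atoms: none
Why: Deprotonation triggers an anionic 1,5 O→O silyl migration (six-membered transition state) from the enol oxygen to the primary alkoxide, driven by enolate formation, and the hindered phenol then protonates the lithium enolate kinetically at C2 from the face opposite the adjacent C3 PMB ether, so that the silyloxymethyl group should end cis to the C3 oxygen (contra-thermodynamic, hence no storage).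

Step 8
Reactants: 12 cis-ketone
Product: 14 (1S,2S,3S,4R)-2-{[(tert-butyldimethylsilyl)oxy]methyl}-1-ethenyl-3-[(4-methoxybenzyl)oxy]-4-methylcyclopentyl acetate, via bromomagnesium alkoxide 13 (not isolated)
Conditions: CH2=CHMgBr, LaCl3·2LiCl (0.3 equiv), THF, −78 °C; then Ac2O, DMAP (cat.), −78 → 0 °C
Reagents that add atoms: vinylmagnesium bromide, C=C[Mg]Br; acetic anhydride, CC(=O)OC(C)=O
Why: 1,2-Addition of the vinyl Grignard reagent, with the lanthanum salt suppressing enolisation, should occur on the ring face opposite both the C2 substituent and the C3 oxygen, placing the new tertiary oxygen cis to them, and the magnesium alkoxide is trapped in the flask as the tertiary acetate.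

Step 9
Reactants: 14 vinyl acetate
Product: 15 (1R,2S,3S,4R)-2-{[(tert-butyldimethylsilyl)oxy]methyl}-1-formyl-3-[(4-methoxybenzyl)oxy]-4-methylcyclopentyl acetate
Conditions: O3, CH2Cl2/MeOH, −78 °C (stop at first excess); Me2S, −78 °C → rt
Reagents that add atoms: ozone, [O-][O+]=O
Why: Ozonolysis with reductive work-up cleaves the only C=C bond, exact dosing at −78 °C should spare the electron-rich PMB arene, and the quaternary C1 cannot epimerise.

Step 10
Reactants: 15 α-acetoxy aldehyde
Product: 16 (1R,2S,3S,4R)-2-{[(tert-butyldimethylsilyl)oxy]methyl}-1-[(1R,2R)-1-hydroxy-2-methylbut-3-en-1-yl]-3-[(4-methoxybenzyl)oxy]-4-methylcyclopentyl acetate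
Conditions: trans-2-butene, KOt-Bu, n-BuLi, THF, −78 → −45 °C; (+)-Ipc2BOMe, −78 °C; BF3·OEt2; then 15, −78 °C; NaBO3·4H2O, THF/H2O, rt
Reagents that add atoms: (E)-crotyl-(+)-diisopinocampheylborane, C/C=C/CB([C@H]1C[C@H]2C[C@@H]([C@@H]1C)C2(C)C)[C@H]1C[C@H]2C[C@@H]([C@@H]1C)C2(C)C, made in the flask from trans-2-butene, C/C=C/C
Why: Brown crotylboration through a chair-like six-membered transition state, in which the E-crotyl geometry gives the 1,2-anti hydroxyl/methyl relationship and the isopinocampheyl groups direct attack to the Re face of the aldehyde (reagent control, here against the Felkin–Anh preference of the α-acetoxy quaternary centre), so that both side-chain stereocentres should be R.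

Step 11
Reactants: 16 homoallylic alcohol
Product: 17 (1R,2R)-1-[(1R,2S,3S,4R)-1-(acetyloxy)-2-{[(tert-butyldimethylsilyl)oxy]methyl}-3-[(4-methoxybenzyl)oxy]-4-methylcyclopentyl]-2-methylbut-3-en-1-yl acetate
Conditions: Ac2O, DMAP, pyridine, CH2Cl2, rt (40 °C if needed)
Reagents that add atoms: acetic anhydride, CC(=O)OC(C)=O
Why: DMAP-catalysed O-acylation of the secondary alcohol, under conditions that on gentle warming would also acetylate the tertiary hydroxyl and so converge on 17 should the acetyl group have moved to the secondary oxygen in step 10.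

Step 12
Reactants: 18 2,2-dimethylbut-3-enoic acid
Product: 19 3,3-dimethylpent-4-en-2-one
Conditions: MeLi (2.2 equiv), Et2O, 0 °C → rt; aq. HCl work-up
Reagents that add atoms: methyllithium, [Li]C
Why: Addition of methyllithium to the lithium carboxylate gives a geminal dialkoxide that survives until work-up, a standard ketone synthesis kept clean here by the α-quaternary centre.

Step 13
Reactants: 17 diacetate with terminal alkene; 19 3,3-dimethylpent-4-en-2-one (5 equiv)
Product: 20 (1R,2R,3E)-1-[(1R,2S,3S,4R)-1-(acetyloxy)-2-{[(tert-butyldimethylsilyl)oxy]methyl}-3-[(4-methoxybenzyl)oxy]-4-methylcyclopentyl]-2,5,5-trimethyl-6-oxohept-3-en-1-yl acetate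
Conditions: second-generation Hoveyda–Grubbs catalyst [RuCl2(=CH-C6H4-2-O-i-Pr)(H2IMes)] (5–10 mol %), toluene, 60 °C
Reagents that add atoms: none
Why: Olefin cross-metathesis between the monosubstituted alkene of 17 and an excess of 19, whose quaternary allylic carbon prevents its own homodimerisation, should give the E-disubstituted alkene under thermodynamic control.

Step 14
Reactants: 20 silyl ether
Product: 21 (1R,2R,3E)-1-[(1R,2S,3S,4R)-1-(acetyloxy)-2-(hydroxymethyl)-3-[(4-methoxybenzyl)oxy]-4-methylcyclopentyl]-2,5,5-trimethyl-6-oxohept-3-en-1-yl acetate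
Conditions: HF·pyridine, pyridine/THF, 0 °C → rt
Reagents that add atoms: none
Why: Fluoride-mediated cleavage of the primary TBS ether under buffered, non-basic conditions that should neither move nor cleave the acetates.

Step 15
Reactants: 21 primary alcohol
Product: 22 (1R,2R,3E)-1-[(1R,2S,3S,4R)-1-(acetyloxy)-2-formyl-3-[(4-methoxybenzyl)oxy]-4-methylcyclopentyl]-2,5,5-trimethyl-6-oxohept-3-en-1-yl acetate
Conditions: Dess–Martin periodinane, NaHCO3, CH2Cl2, 0 °C → rt
Reagents that add atoms: none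
Why: Dess–Martin oxidation under buffered neutral conditions should give the aldehyde without epimerising C2 or eliminating the β-oxygen substituents.

Step 16
Reactants: 22 aldehyde
Product: 23 (1R,2R,3E)-1-[(1R,2S,3S,4R)-1-(acetyloxy)-3-[(4-methoxybenzyl)oxy]-4-methyl-2-[(1E)-2-methyl-3-oxoprop-1-en-1-yl]cyclopentyl]-2,5,5-trimethyl-6-oxohept-3-en-1-yl acetate
Conditions: Ph3P=C(CH3)CHO (1.5 equiv), toluene, 80 °C
Reagents that add atoms: 2-(triphenylphosphoranylidene)propanal, CC(C=O)=P(c1ccccc1)(c1ccccc1)c1ccccc1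
Why: Wittig olefination with the stabilised α-methyl ylide is E-selective and should react with the aldehyde only, the hindered methyl ketone being inert to it.

Step 17
Reactants: 23 PMB ether
Product: 24 (1R,2R,3E)-1-[(1R,2S,3S,4R)-1-(acetyloxy)-3-hydroxy-4-methyl-2-[(1E)-2-methyl-3-oxoprop-1-en-1-yl]cyclopentyl]-2,5,5-trimethyl-6-oxohept-3-en-1-yl acetate
Conditions: DDQ, CH2Cl2/pH 7 buffer, 0 °C → rt
Reagents that add atoms: none
Why: Oxidative PMB cleavage by DDQ at the electron-rich benzylic position, towards which the acetates, the enal, the ketone and the alkenes should be inert.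

Step 18
Reactants: 24 secondary alcohol
Product: 25 target, (1R,2R,3E)-1-[(1R,2S,3S,4R)-1-(acetyloxy)-3-(benzoyloxy)-4-methyl-2-[(1E)-2-methyl-3-oxoprop-1-en-1-yl]cyclopentyl]-2,5,5-trimethyl-6-oxohept-3-en-1-yl acetate
Conditions: BzCl, DMAP, pyridine, CH2Cl2, 0 °C → rt
Reagents that add atoms: benzoyl chloride, O=C(Cl)c1ccccc1
Why: DMAP-catalysed O-acylation of the only free hydroxyl, with retention at C3.

**Compound list**

1 | methyl acetoacetate | COC(=O)CC(C)=O | starting material
2 | methyl 2-diazo-3-oxobutanoate | COC(=O)C(=[N+]=[N-])C(C)=O | intermediate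
3 | methyl 3-[(tert-butyldimethylsilyl)oxy]-2-diazobut-3-enoate | COC(=O)C(=[N+]=[N-])C(=C)O[Si](C)(C)C(C)(C)C | intermediate
4 | 4-methoxybenzyl alcohol | COc1ccc(CO)cc1 | starting material
5 | allyl bromide | C=CCBr | starting material
6 | allyl 4-methoxybenzyl ether | C=CCOCc1ccc(OC)cc1 | intermediate
7 | (E)-1-methoxy-4-[(prop-1-en-1-yloxy)methyl]benzene | C/C=C/OCc1ccc(OC)cc1 | intermediate
8 | methyl (4R,5S)-2-[(tert-butyldimethylsilyl)oxy]-5-[(4-methoxybenzyl)oxy]-4-methylcyclopent-1-ene-1-carboxylate | COC(=O)C1=C(O[Si](C)(C)C(C)(C)C)C[C@@H](C)[C@@H]1OCc2ccc(OC)cc2 | intermediate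
9 | [(4R,5S)-2-[(tert-butyldimethylsilyl)oxy]-5-[(4-methoxybenzyl)oxy]-4-methylcyclopent-1-en-1-yl]methanol | OCC1=C(O[Si](C)(C)C(C)(C)C)C[C@@H](C)[C@@H]1OCc2ccc(OC)cc2 | intermediate
10 | lithium alkoxide of 9 (not isolated) | [Li]OCC1=C(O[Si](C)(C)C(C)(C)C)C[C@@H](C)[C@@H]1OCc2ccc(OC)cc2 | intermediate
11 | lithium enolate, lithium (3S,4R)-2-{[(tert-butyldimethylsilyl)oxy]methyl}-3-[(4-methoxybenzyl)oxy]-4-methylcyclopent-1-en-1-olate (not isolated) | CC(C)(C)[Si](C)(C)OCC1=C(O[Li])C[C@@H](C)[C@@H]1OCc2ccc(OC)cc2 | intermediate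
12 | (2S,3S,4R)-2-{[(tert-butyldimethylsilyl)oxy]methyl}-3-[(4-methoxybenzyl)oxy]-4-methylcyclopentan-1-one | O=C1C[C@@H](C)[C@H](OCc2ccc(OC)cc2)[C@@H]1CO[Si](C)(C)C(C)(C)C | intermediate
13 | bromomagnesium (1S,2S,3S,4R)-2-{[(tert-butyldimethylsilyl)oxy]methyl}-1-ethenyl-3-[(4-methoxybenzyl)oxy]-4-methylcyclopentan-1-olate (not isolated) | C=C[C@@]1(O[Mg]Br)C[C@@H](C)[C@H](OCc2ccc(OC)cc2)[C@@H]1CO[Si](C)(C)C(C)(C)C | intermediate
14 | (1S,2S,3S,4R)-2-{[(tert-butyldimethylsilyl)oxy]methyl}-1-ethenyl-3-[(4-methoxybenzyl)oxy]-4-methylcyclopentyl acetate | C=C[C@@]1(OC(C)=O)C[C@@H](C)[C@H](OCc2ccc(OC)cc2)[C@@H]1CO[Si](C)(C)C(C)(C)C | intermediate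
15 | (1R,2S,3S,4R)-2-{[(tert-butyldimethylsilyl)oxy]methyl}-1-formyl-3-[(4-methoxybenzyl)oxy]-4-methylcyclopentyl acetate | O=C[C@@]1(OC(C)=O)C[C@@H](C)[C@H](OCc2ccc(OC)cc2)[C@@H]1CO[Si](C)(C)C(C)(C)C | intermediate
16 | (1R,2S,3S,4R)-2-{[(tert-butyldimethylsilyl)oxy]methyl}-1-[(1R,2R)-1-hydroxy-2-methylbut-3-en-1-yl]-3-[(4-methoxybenzyl)oxy]-4-methylcyclopentyl acetate | O[C@H]([C@H](C)C=C)[C@@]1(OC(C)=O)C[C@@H](C)[C@H](OCc2ccc(OC)cc2)[C@@H]1CO[Si](C)(C)C(C)(C)C | intermediate
17 | (1R,2R)-1-[(1R,2S,3S,4R)-1-(acetyloxy)-2-{[(tert-butyldimethylsilyl)oxy]methyl}-3-[(4-methoxybenzyl)oxy]-4-methylcyclopentyl]-2-methylbut-3-en-1-yl acetate | CC(=O)O[C@H]([C@H](C)C=C)[C@@]1(OC(C)=O)C[C@@H](C)[C@H](OCc2ccc(OC)cc2)[C@@H]1CO[Si](C)(C)C(C)(C)C | intermediate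
18 | 2,2-dimethylbut-3-enoic acid | C=CC(C)(C)C(=O)O | starting material
19 | 3,3-dimethylpent-4-en-2-one | C=CC(C)(C)C(C)=O | intermediate
20 | (1R,2R,3E)-1-[(1R,2S,3S,4R)-1-(acetyloxy)-2-{[(tert-butyldimethylsilyl)oxy]methyl}-3-[(4-methoxybenzyl)oxy]-4-methylcyclopentyl]-2,5,5-trimethyl-6-oxohept-3-en-1-yl acetate | CC(=O)O[C@H]([C@H](C)/C=C/C(C)(C)C(C)=O)[C@@]1(OC(C)=O)C[C@@H](C)[C@H](OCc2ccc(OC)cc2)[C@@H]1CO[Si](C)(C)C(C)(C)C | intermediate
21 | (1R,2R,3E)-1-[(1R,2S,3S,4R)-1-(acetyloxy)-2-(hydroxymethyl)-3-[(4-methoxybenzyl)oxy]-4-methylcyclopentyl]-2,5,5-trimethyl-6-oxohept-3-en-1-yl acetate | CC(=O)O[C@H]([C@H](C)/C=C/C(C)(C)C(C)=O)[C@@]1(OC(C)=O)C[C@@H](C)[C@H](OCc2ccc(OC)cc2)[C@@H]1CO | intermediate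
22 | (1R,2R,3E)-1-[(1R,2S,3S,4R)-1-(acetyloxy)-2-formyl-3-[(4-methoxybenzyl)oxy]-4-methylcyclopentyl]-2,5,5-trimethyl-6-oxohept-3-en-1-yl acetate | CC(=O)O[C@H]([C@H](C)/C=C/C(C)(C)C(C)=O)[C@@]1(OC(C)=O)C[C@@H](C)[C@H](OCc2ccc(OC)cc2)[C@@H]1C=O | intermediate
23 | (1R,2R,3E)-1-[(1R,2S,3S,4R)-1-(acetyloxy)-3-[(4-methoxybenzyl)oxy]-4-methyl-2-[(1E)-2-methyl-3-oxoprop-1-en-1-yl]cyclopentyl]-2,5,5-trimethyl-6-oxohept-3-en-1-yl acetate | CC(=O)O[C@H]([C@H](C)/C=C/C(C)(C)C(C)=O)[C@@]1(OC(C)=O)C[C@@H](C)[C@H](OCc2ccc(OC)cc2)[C@@H]1/C=C(\C)C=O | intermediate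
24 | (1R,2R,3E)-1-[(1R,2S,3S,4R)-1-(acetyloxy)-3-hydroxy-4-methyl-2-[(1E)-2-methyl-3-oxoprop-1-en-1-yl]cyclopentyl]-2,5,5-trimethyl-6-oxohept-3-en-1-yl acetate | CC(=O)O[C@H]([C@H](C)/C=C/C(C)(C)C(C)=O)[C@@]1(OC(C)=O)C[C@@H](C)[C@H](O)[C@@H]1/C=C(\C)C=O | intermediate
25 | (1R,2R,3E)-1-[(1R,2S,3S,4R)-1-(acetyloxy)-3-(benzoyloxy)-4-methyl-2-[(1E)-2-methyl-3-oxoprop-1-en-1-yl]cyclopentyl]-2,5,5-trimethyl-6-oxohept-3-en-1-yl acetate | CC(=O)O[C@H]([C@H](C)/C=C/C(C)(C)C(C)=O)[C@@]1(OC(C)=O)C[C@@H](C)[C@H](OC(=O)c2ccccc2)[C@@H]1/C=C(\C)C=O | target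

**Step count and risks**

Total steps: 18. Longest linear sequence: 15 (steps 1, 2, 5–11, 13–18).

Steps most likely to fail:

Step 5. The enol ether may attack the carbenoid carbon instead of the vinylogous terminus (cyclopropanation and ring expansion to the regioisomeric cyclopentene), enantiocontrol at the remote terminus may be weak, or the oxocarbenium may lose its PMB group before ring closure. Fallback: the two bonds are formed in two separate polar stages. Starting from compound 1, γ-bromination (Br2, CHCl3, 0 °C → rt) would give methyl 4-bromo-3-oxobutanoate F1. Enantioselective photoredox organocatalytic α-alkylation of propanal with F1 (chiral imidazolidinone·TfOH, Ru(bpy)3Cl2, 2,6-lutidine, DMF, visible light) would form C4–C5 and give methyl (5R)-5-methyl-3,6-dioxohexanoate F2. Intramolecular aldol addition of the β-keto ester carbon to the aldehyde (MgBr2·OEt2, Et3N, CH2Cl2, −20 °C) would form C2–C3 and give methyl (4R,5S)-5-hydroxy-4-methyl-2-oxocyclopentane-1-carboxylate F3, with the hydroxyl trans to the methyl under reversible conditions. PMB protection (4-methoxybenzyl trichloroacetimidate, La(OTf)3, toluene) would give methyl (4R,5S)-5-[(4-methoxybenzyl)oxy]-4-methyl-2-oxocyclopentane-1-carboxylate F4, and enol silylation (TBSOTf, Et3N, CH2Cl2) returns to compound 8.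

Step 7. The silyl migration may be slow enough for the enolate to expel the C3 alkoxy group (β-elimination), or protonation and later epimerisation may deliver the more stable 2,3-trans ketone. Fallback: C2 is set by syn-hydrogenation instead of by protonation. Starting from compound 9, hydrogenation of the tetrasubstituted enol ether double bond from the face opposite the PMB ether (H2, Rh/Al2O3, EtOAc) would give [(1S,2S,3R,5R)-5-[(tert-butyldimethylsilyl)oxy]-2-[(4-methoxybenzyl)oxy]-3-methylcyclopentyl]methanol F5. Base-catalysed migration of the silyl group from the secondary to the neighbouring cis primary oxygen (KOt-Bu cat., THF, 0 °C) would give (1R,2R,3S,4R)-2-{[(tert-butyldimethylsilyl)oxy]methyl}-3-[(4-methoxybenzyl)oxy]-4-methylcyclopentan-1-ol F6. Dess–Martin oxidation (NaHCO3, CH2Cl2) then returns to compound 12 without any enolate.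

Step 10. Reagent control opposes the Felkin–Anh preference of the α-acetoxy quaternary centre (mismatched double stereodifferentiation), and addition to the neopentyl-type aldehyde may be slow. Fallback: substrate control is used twice instead. Starting from compound 15, crotylboration with (Z)-crotylboronic acid pinacol ester (toluene, rt) should follow the Felkin–Anh preference and give the 1,2-syn adduct (1R,2S,3S,4R)-2-{[(tert-butyldimethylsilyl)oxy]methyl}-1-[(1S,2R)-1-hydroxy-2-methylbut-3-en-1-yl]-3-[(4-methoxybenzyl)oxy]-4-methylcyclopentyl acetate F7. Dess–Martin oxidation would give (1R,2S,3S,4R)-2-{[(tert-butyldimethylsilyl)oxy]methyl}-3-[(4-methoxybenzyl)oxy]-4-methyl-1-[(2R)-2-methylbut-3-enoyl]cyclopentyl acetate F8. Hydride reduction under Felkin–Anh control (NaBH4, CeCl3·7H2O, MeOH, −78 °C) should then set the carbinol centre R and return to compound 16.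

**Further compounds**

F1 | step 5 | methyl 4-bromo-3-oxobutanoate | COC(=O)CC(=O)CBr
F2 | step 5 | methyl (5R)-5-methyl-3,6-dioxohexanoate | COC(=O)CC(=O)C[C@@H](C)C=O
F3 | step 5 | methyl (4R,5S)-5-hydroxy-4-methyl-2-oxocyclopentane-1-carboxylate | COC(=O)C1C(=O)C[C@@H](C)[C@@H]1O
F4 | step 5 | methyl (4R,5S)-5-[(4-methoxybenzyl)oxy]-4-methyl-2-oxocyclopentane-1-carboxylate | COC(=O)C1C(=O)C[C@@H](C)[C@@H]1OCc2ccc(OC)cc2
F5 | step 7 | [(1S,2S,3R,5R)-5-[(tert-butyldimethylsilyl)oxy]-2-[(4-methoxybenzyl)oxy]-3-methylcyclopentyl]methanol | CC(C)(C)[Si](C)(C)O[C@@H]1C[C@@H](C)[C@H](OCc2ccc(OC)cc2)[C@@H]1CO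
F6 | step 7 | (1R,2R,3S,4R)-2-{[(tert-butyldimethylsilyl)oxy]methyl}-3-[(4-methoxybenzyl)oxy]-4-methylcyclopentan-1-ol | O[C@@H]1C[C@@H](C)[C@H](OCc2ccc(OC)cc2)[C@@H]1CO[Si](C)(C)C(C)(C)C
F7 | step 10 | (1R,2S,3S,4R)-2-{[(tert-butyldimethylsilyl)oxy]methyl}-1-[(1S,2R)-1-hydroxy-2-methylbut-3-en-1-yl]-3-[(4-methoxybenzyl)oxy]-4-methylcyclopentyl acetate | O[C@@H]([C@H](C)C=C)[C@@]1(OC(C)=O)C[C@@H](C)[C@H](OCc2ccc(OC)cc2)[C@@H]1CO[Si](C)(C)C(C)(C)C
F8 | step 10 | (1R,2S,3S,4R)-2-{[(tert-butyldimethylsilyl)oxy]methyl}-3-[(4-methoxybenzyl)oxy]-4-methyl-1-[(2R)-2-methylbut-3-enoyl]cyclopentyl acetate | O=C([C@H](C)C=C)[C@@]1(OC(C)=O)C[C@@H](C)[C@H](OCc2ccc(OC)cc2)[C@@H]1CO[Si](C)(C)C(C)(C)C
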